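The synthesis rests on building ring A last, by a Dötz benzannulation on a preformed pyran. The feature exploited is the hydroquinone pattern of ring A: oxygens at C5 and C8 para to each other, C6 and C7 unsubstituted, and C4a=C8a already present as the enol-ether double bond of a dihydropyran. In one thermal operation the carbene carbon (future C8), the two alkyne carbons (C7, C6) and one CO ligand (C5) are stitched onto that double bond, giving three C–C bonds and the aromatic ring. The precursor is the (4S,6R)-dihydropyranyl methoxycarbene chromium complex 10, whose future C2 stereocentre comes from a catalytic asymmetric hetero-Diels–Alder reaction and whose O4 is masked as a triisopropylsilyl ether.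

Key step: step 5

Assumption: the (S)-BINOL/Ti(OiPr)4 catalyst is taken to deliver the (R)-pyranone from an unbranched aliphatic aldehyde, by analogy with its allylation and aldol chemistry. The configuration is to be confirmed on alcohol 5 (Mosher esters), and (R)-BINOL is used instead if the sense proves opposite.

Remark on the precursor: O4 carries a triisopropylsilyl group, not a tert-butyldimethylsilyl group, because Si–CH3 groups compete for t-BuLi in the lithiation of silylated glycals. The aryl–Si bond is cleaved with acid only after C4 has become a ketone, because a C4–O bond flanked by the O1 and O5 donors would ionise under acid.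

**Step 1**
Reactants: 1 hexadecanal; 2 Danishefsky's diene
Product: 4 (R)-2-pentadecyl-2,3-dihydro-4H-pyran-4-one, via silylated aldol adduct 3 (not isolated)
Conditions: (S)-BINOL (20 mol %), Ti(OiPr)4 (10 mol %), CF3CO2H (cat.), 4 Å MS, Et2O, −20 °C; then CF3CO2H, CH2Cl2, 0 °C → rt
Reagents that add atoms: none
Why: Catalytic asymmetric hetero-Diels–Alder reaction of the Danishefsky–Keck type, in which the chiral BINOL–titanium Lewis acid directs Mukaiyama aldol attack of the diene terminus on one aldehyde face (this sets C2 as R) and acid then closes the ring by oxa-Michael addition with loss of methanol.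

**Step 2**
Reactants: 4 (R)-2-pentadecyl-2,3-dihydro-4H-pyran-4-one
Product: 5 (2R,4S)-2-pentadecyl-3,4-dihydro-2H-pyran-4-ol
Conditions: NaBH4, CeCl3·7H2O, MeOH, −78 → −20 °C; aq. NaHCO3 work-up
Reagents that add atoms: none
Why: Luche 1,2-reduction of the vinylogous ester, in which hydride adds axially to the half-chair with the pentadecyl group pseudo-equatorial and should give the cis (4S) alcohol, a temporary centre that is erased in step 8.

**Step 3**
Reactants: 5 (2R,4S)-2-pentadecyl-3,4-dihydro-2H-pyran-4-ol
Product: 6 triisopropyl{[(2R,4S)-2-pentadecyl-3,4-dihydro-2H-pyran-4-yl]oxy}silane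
Conditions: TIPSCl, imidazole, DMAP (cat.), DMF, rt → 40 °C
Reagents that add atoms: triisopropylsilyl chloride, CC(C)[Si](Cl)(C(C)C)C(C)C
Why: Base-mediated silylation of a secondary allylic alcohol under non-acidic conditions that spare the enol ether, giving a silyl ether without Si–CH3 protons for the lithiation that follows.

**Step 4**
Reactants: 6 triisopropyl{[(2R,4S)-2-pentadecyl-3,4-dihydro-2H-pyran-4-yl]oxy}silane; 7 chromium hexacarbonyl Cr(CO)6
Product: 10 pentacarbonyl{methoxy[(4S,6R)-6-pentadecyl-4-(triisopropylsilyloxy)-5,6-dihydro-4H-pyran-2-yl]methylidene}chromium, via vinyllithium 8 (not isolated), via lithium acylchromate 9 (not isolated)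
Conditions: t-BuLi (pentane), THF, −78 → 0 °C; Cr(CO)6, THF, −78 °C → rt; evaporate; MeOTf, CH2Cl2, −40 → 0 °C
Reagents that add atoms: methyl trifluoromethanesulfonate, COS(=O)(=O)C(F)(F)F
Why: Fischer carbene synthesis on a glycal-type substrate, in which the vinylic C–H next to the ring oxygen is lithiated (surplus base is consumed by THF on warming), the vinyllithium adds to a CO ligand, and the hard methylating agent alkylates the acylchromate oxygen, all remote from both stereocentres.

**Step 5**
Reactants: 10 pentacarbonyl{methoxy[(4S,6R)-6-pentadecyl-4-(triisopropylsilyloxy)-5,6-dihydro-4H-pyran-2-yl]methylidene}chromium; 11 trimethylsilylacetylene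
Product: 13 (2R,4S)-8-methoxy-2-pentadecyl-4-(triisopropylsilyloxy)-6-(trimethylsilyl)chroman-5-ol, via arene tricarbonylchromium complex 12 (not isolated)
Conditions: HC≡CSiMe3 (3 equiv), t-BuOMe (0.05 M, degassed), sealed tube, 55 °C; then air, Et2O, daylight, rt; Et3N-deactivated silica
Reagents that add atoms: none
Why: Heating releases a cis CO ligand from 10, the alkyne binds and inserts into the Cr=C bond with its CH terminus joined to the carbene carbon (C8–C7), CO inserts at the silyl-bearing carbon (C6–C5) to give a chromium-bound dienylketene, and 6π-electrocyclization forms C5–C4a; enolization gives the 4-methoxyphenol as its Cr(CO)3 complex 12, which air and light strip to 13. The closest known reaction type is the Dötz benzannulation of 2-oxacycloalkenyl (glycal-derived) methoxycarbene chromium complexes with alkynes, which delivers chromans. Ring A is closed by a disrotatory 6π-electrocyclic closure of the metal-templated dienylketene, not by a polar cyclization. No stereocentre is created: C2 (step 1) and C4 (step 2) lie outside the reacting π system, and the planar chirality of 12 vanishes on decomplexation. The one selectivity needed is chemoselectivity for CO insertion and six-membered closure over cyclopentannulation or furan formation, which an alkenyl methoxycarbene on chromium in an ether solvent at moderate temperature favours; the regiochemistry (bulky silyl group next to the CO-derived C5) is immaterial because C6 and C7 both end as CH.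

**Step 6**
Reactants: 13 (2R,4S)-8-methoxy-2-pentadecyl-4-(triisopropylsilyloxy)-6-(trimethylsilyl)chroman-5-ol
Product: 14 {[(2R,4S)-5,8-dimethoxy-2-pentadecyl-6-(trimethylsilyl)chroman-4-yl]oxy}triisopropylsilane
Conditions: MeI, K2CO3, DMF, rt (Ar)
Reagents that add atoms: iodomethane, CI
Why: Williamson O-methylation of the phenoxide turns the oxidation-prone 4-methoxyphenol into a robust hydroquinone dimethyl ether before the alcohol oxidation, and any premature loss of the C6 silyl group here is harmless because step 9 removes it anyway.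

**Step 7**
Reactants: 14 {[(2R,4S)-5,8-dimethoxy-2-pentadecyl-6-(trimethylsilyl)chroman-4-yl]oxy}triisopropylsilane
Product: 15 (2R,4S)-5,8-dimethoxy-2-pentadecyl-6-(trimethylsilyl)chroman-4-ol
Conditions: Bu4NF, THF, 0 °C → rt
Reagents that add atoms: none
Why: Fluoride-driven cleavage of the O–Si bond under basic conditions, which leaves the aryl–SiMe3 bond of the electron-rich ring and the ionisation-prone benzylic C4–O bond untouched.

**Step 8**
Reactants: 15 (2R,4S)-5,8-dimethoxy-2-pentadecyl-6-(trimethylsilyl)chroman-4-ol
Product: 16 (R)-5,8-dimethoxy-2-pentadecyl-6-(trimethylsilyl)chroman-4-one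
Conditions: Dess–Martin periodinane, NaHCO3, CH2Cl2, 0 °C → rt
Reagents that add atoms: none
Why: Buffered Dess–Martin oxidation of the secondary benzylic alcohol to the aryl ketone, which does not attack the fully etherified arene and removes the auxiliary C4 centre while leaving C2 (R) alone.

**Step 9**
Reactants: 16 (R)-5,8-dimethoxy-2-pentadecyl-6-(trimethylsilyl)chroman-4-one
Product: 18 (R)-5,8-dihydroxy-2-pentadecylchroman-4-one, via dimethoxychromanone 17 (not isolated)
Conditions: CF3CO2H, CH2Cl2, 0 °C → rt; evaporate (toluene); BBr3, CH2Cl2, −78 → 0 °C; MeOH, then H2O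
Reagents that add atoms: none
Why: Acid ipso-protodesilylation at C6 (ortho to the C5 ether and para to O1, helped by the β-silicon effect) is now safe because no benzylic leaving group remains, and BBr3 then cleaves both aryl methyl ethers by bromide attack at methyl (chelation-assisted at C5) under cold acidic conditions that avoid the base-induced retro-oxa-Michael pathway that would racemise C2.

**Compound list**

1 | hexadecanal | CCCCCCCCCCCCCCCC=O | starting material
2 | Danishefsky's diene, (E)-1-methoxy-3-(trimethylsilyloxy)buta-1,3-diene | CO/C=C/C(=C)O[Si](C)(C)C | starting material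
3 | (5R,1E)-1-methoxy-5-(trimethylsilyloxy)icos-1-en-3-one | CCCCCCCCCCCCCCC[C@@H](O[Si](C)(C)C)CC(=O)/C=C/OC | intermediate (not isolated)
4 | (R)-2-pentadecyl-2,3-dihydro-4H-pyran-4-one | CCCCCCCCCCCCCCC[C@@H]1CC(=O)C=CO1 | intermediate
5 | (2R,4S)-2-pentadecyl-3,4-dihydro-2H-pyran-4-ol (cis) | CCCCCCCCCCCCCCC[C@@H]1C[C@H](O)C=CO1 | intermediate
6 | triisopropyl{[(2R,4S)-2-pentadecyl-3,4-dihydro-2H-pyran-4-yl]oxy}silane | CCCCCCCCCCCCCCC[C@@H]1C[C@H](O[Si](C(C)C)(C(C)C)C(C)C)C=CO1 | intermediate
7 | chromium hexacarbonyl, Cr(CO)6 | O=C=[Cr](=C=O)(=C=O)(=C=O)(=C=O)=C=O | starting material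
8 | [(4S,6R)-6-pentadecyl-4-(triisopropylsilyloxy)-5,6-dihydro-4H-pyran-2-yl]lithium | CCCCCCCCCCCCCCC[C@@H]1C[C@H](O[Si](C(C)C)(C(C)C)C(C)C)C=C([Li])O1 | intermediate (not isolated)
9 | lithium pentacarbonyl{[(4S,6R)-6-pentadecyl-4-(triisopropylsilyloxy)-5,6-dihydro-4H-pyran-2-yl]carbonyl}chromate | CCCCCCCCCCCCCCC[C@@H]1C[C@H](O[Si](C(C)C)(C(C)C)C(C)C)C=C(O1)C([O-])=[Cr](=C=O)(=C=O)(=C=O)(=C=O)=C=O.[Li+] | intermediate (not isolated)
10 | pentacarbonyl{methoxy[(4S,6R)-6-pentadecyl-4-(triisopropylsilyloxy)-5,6-dihydro-4H-pyran-2-yl]methylidene}chromium | CCCCCCCCCCCCCCC[C@@H]1C[C@H](O[Si](C(C)C)(C(C)C)C(C)C)C=C(O1)C(OC)=[Cr](=C=O)(=C=O)(=C=O)(=C=O)=C=O | intermediate (precursor of the key step)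
11 | trimethylsilylacetylene | C#C[Si](C)(C)C | starting material
12 | tricarbonyl{η6-(2R,4S)-8-methoxy-2-pentadecyl-4-(triisopropylsilyloxy)-6-(trimethylsilyl)chroman-5-ol}chromium (η6 bonding written as a dot) | CCCCCCCCCCCCCCC[C@@H]1C[C@H](O[Si](C(C)C)(C(C)C)C(C)C)c2c(O)c([Si](C)(C)C)cc(OC)c2O1.O=C=[Cr](=C=O)=C=O | intermediate (not isolated)
13 | (2R,4S)-8-methoxy-2-pentadecyl-4-(triisopropylsilyloxy)-6-(trimethylsilyl)chroman-5-ol | CCCCCCCCCCCCCCC[C@@H]1C[C@H](O[Si](C(C)C)(C(C)C)C(C)C)c2c(O)c([Si](C)(C)C)cc(OC)c2O1 | intermediate (product of the key step)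
14 | {[(2R,4S)-5,8-dimethoxy-2-pentadecyl-6-(trimethylsilyl)chroman-4-yl]oxy}triisopropylsilane | CCCCCCCCCCCCCCC[C@@H]1C[C@H](O[Si](C(C)C)(C(C)C)C(C)C)c2c(OC)c([Si](C)(C)C)cc(OC)c2O1 | intermediate
15 | (2R,4S)-5,8-dimethoxy-2-pentadecyl-6-(trimethylsilyl)chroman-4-ol | CCCCCCCCCCCCCCC[C@@H]1C[C@H](O)c2c(OC)c([Si](C)(C)C)cc(OC)c2O1 | intermediate
16 | (R)-5,8-dimethoxy-2-pentadecyl-6-(trimethylsilyl)chroman-4-one | CCCCCCCCCCCCCCC[C@@H]1CC(=O)c2c(OC)c([Si](C)(C)C)cc(OC)c2O1 | intermediate
17 | (R)-5,8-dimethoxy-2-pentadecylchroman-4-one | CCCCCCCCCCCCCCC[C@@H]1CC(=O)c2c(OC)ccc(OC)c2O1 | intermediate (not isolated)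
18 | (R)-5,8-dihydroxy-2-pentadecylchroman-4-one | CCCCCCCCCCCCCCC[C@@H]1CC(=O)c2c(O)ccc(O)c2O1 | target

**Totals**

Total step count: 9. Longest linear sequence: 9 steps (1 → 18).

**Steps most likely to fail**

Step 5 (benzannulation). After CO loss and alkyne insertion the intermediate may be diverted into five-membered-ring formation without CO insertion, or the ketene may fail to close. The volatile alkyne may also oligomerise, and the electron-rich phenol may lose its C6 silyl group or oxidise during decomplexation. The fallback abandons the carbene chemistry and builds the pyranone onto a ready-made arene, setting out from 1 and returning at 17. Hexadecanal 1 is allylated with Bu3SnCH2CH=CH2 under (R)-BINOL/Ti(OiPr)4 catalysis (Keck allylation) to (S)-nonadec-1-en-4-ol F1. Mitsunobu etherification with 2,5-dimethoxyphenol (PPh3, DIAD, toluene, 0 °C) inverts the carbinol centre and gives 1,4-dimethoxy-2-{[(4R)-nonadec-1-en-4-yl]oxy}benzene F2. Lemieux–Johnson cleavage (OsO4 cat., NaIO4, 2,6-lutidine, dioxane/H2O) gives (R)-3-(2,5-dimethoxyphenoxy)octadecanal F3, and Pinnick oxidation (NaClO2, NaH2PO4, 2-methyl-2-butene) gives (R)-3-(2,5-dimethoxyphenoxy)octadecanoic acid F4. Intramolecular Friedel–Crafts acylation (Eaton's reagent, P2O5 in CH3SO3H, rt) at the only free position ortho to the ether oxygen closes the pyranone to 17, which re-enters at the BBr3 stage of step 9.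

Step 4 (carbene complex). Lithiation may be incomplete, surplus t-BuLi may attack Cr(CO)6 and contaminate the product with a tert-butyl carbene, and the acylchromate may decompose during methylation. The fallback generates the vinyllithium by tin–lithium exchange from a purified stannane, setting out from 6 and returning at 10. Compound 6 is metalated (t-BuLi, THF, −78 → 0 °C) and quenched with Bu3SnCl to tributyl[(4S,6R)-6-pentadecyl-4-(triisopropylsilyloxy)-5,6-dihydro-4H-pyran-2-yl]stannane F5, which is purified on basic alumina. Treatment with n-BuLi (1.0 equiv, THF, −78 °C) then gives 8 free of excess base, and addition to Cr(CO)6 and methylation with Me3OBF4 in CH2Cl2 give 10.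

Step 9 (desilylation and demethylation). The C8 ether may cleave incompletely, the Lewis acid may open the O1–C2 bond or erode the C2 configuration through reversible ring opening, and boron may attack the silyl-bearing carbon if protodesilylation is incomplete. The fallback replaces Lewis-acid dealkylation by an oxidation–reduction pair, setting out from 17 (isolated after the CF3CO2H stage) and returning at 18. Oxidative demethylation with (NH4)2Ce(NO3)6 in MeCN/H2O at 0 °C gives the quinone (R)-2-pentadecyl-2,3-dihydro-4H-chromene-4,5,8-trione F6. This is reduced at once in a two-phase mixture with aqueous Na2S2O4 (EtOAc, rt) to the hydroquinone 18, with no base or strong Lewis acid.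

**Further compounds**

F1 | step 5 | (S)-nonadec-1-en-4-ol | CCCCCCCCCCCCCCC[C@H](O)CC=C
F2 | step 5 | 1,4-dimethoxy-2-{[(4R)-nonadec-1-en-4-yl]oxy}benzene | CCCCCCCCCCCCCCC[C@@H](Oc1cc(OC)ccc1OC)CC=C
F3 | step 5 | (R)-3-(2,5-dimethoxyphenoxy)octadecanal | CCCCCCCCCCCCCCC[C@@H](Oc1cc(OC)ccc1OC)CC=O
F4 | step 5 | (R)-3-(2,5-dimethoxyphenoxy)octadecanoic acid | CCCCCCCCCCCCCCC[C@@H](Oc1cc(OC)ccc1OC)CC(=O)O
F5 | step 4 | tributyl[(4S,6R)-6-pentadecyl-4-(triisopropylsilyloxy)-5,6-dihydro-4H-pyran-2-yl]stannane | CCCCCCCCCCCCCCC[C@@H]1C[C@H](O[Si](C(C)C)(C(C)C)C(C)C)C=C(O1)[Sn](CCCC)(CCCC)CCCC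
F6 | step 9 | (R)-2-pentadecyl-2,3-dihydro-4H-chromene-4,5,8-trione | CCCCCCCCCCCCCCC[C@@H]1CC(=O)C2=C(O1)C(=O)C=CC2=O
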